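**Assumption:** the target has no stereocentres or stereogenic axes (every sp3 carbon is a CH2 or CH3), so it is achiral and no enantiocontrol is needed.

## Retrosynthetic overview

1. The last bond made is ring-A C(aryl)–CH2 of the bibenzyl bridge: an aryl radical from a fully substituted, unprotected ring-A iodide adds to the terminus of 3-vinylphenol (anti-Markovnikov radical hydroarylation).
2. The ring-A iodide comes from 3-iodo-5-methoxyphenol by ortho,ortho-C-benzylation of its sodium phenoxide with 4-(bromomethyl)phenyl pivalate.
3. 3-Iodo-5-methoxyphenol comes from 3-iodophenol (O-methylation, then Ir C–H borylation/oxidation). The benzyl bromide comes from p-cresol (pivaloylation, benzylic bromination). 3-Vinylphenol comes from 3-iodophenol and potassium vinyltrifluoroborate.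
4. No ring is constructed: all four benzene rings are bought intact (p-cresol twice, 3-iodophenol twice).

## Route

**Step 1**
Reactants: 1, p-cresol (4-methylphenol)
Product: 2, 4-methylphenyl pivalate
Conditions: PivCl, Et3N, DMAP (cat.), CH2Cl2, 0 °C → rt
Reagents that add atoms: pivaloyl chloride, CC(C)(C)C(Cl)=O
Why: Simple O-acylation of the phenol; the pivalate deactivates the ring toward electrophilic bromination in step 2 and prevents p-quinone methide formation from the benzyl bromide in step 5.

**Step 2**
Reactants: 2, 4-methylphenyl pivalate
Product: 3, 4-(bromomethyl)phenyl pivalate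
Conditions: NBS (1.05 equiv), AIBN (5 mol%), PhCF3, reflux
Reagents that add atoms: N-bromosuccinimide, O=C1CCC(=O)N1Br
Why: Wohl–Ziegler radical bromination; the aryl CH3 is the only benzylic C–H, and the tert-butyl C–H bonds and the ester-deactivated ring do not react.

**Step 3**
Reactants: 4, 3-iodophenol
Product: 5, 3-iodoanisole
Conditions: MeI, K2CO3, acetone, reflux
Reagents that add atoms: iodomethane, CI
Why: Williamson O-methylation of the phenoxide; the aryl iodide is inert to these conditions.

**Step 4**
Reactants: 5, 3-iodoanisole
Product: 7, 3-iodo-5-methoxyphenol, via boronate 6, 2-(3-iodo-5-methoxyphenyl)-4,4,5,5-tetramethyl-1,3,2-dioxaborolane (not isolated)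
Conditions: [Ir(OMe)(cod)]2 (1.5 mol%), dtbpy (3 mol%), B2pin2 (0.7 equiv), THF, 60 °C; then 30% H2O2, aq NaOH, 0 °C → rt
Reagents that add atoms: hydrogen peroxide, OO (supplies the phenolic oxygen); B2pin2, CC1(C)OB(OC1(C)C)B1OC(C)(C)C(C)(C)O1, is used but leaves no atoms in 7
Why: Sterically controlled Ir-catalysed C–H borylation of a 1,3-disubstituted arene goes to C5, the only C–H with no ortho substituent, and the C–B bond is then oxidised to C–OH in the same pot; aryl halides are tolerated by the Ir tris-boryl catalyst.

**Step 5**
Reactants: 7, 3-iodo-5-methoxyphenol; 3, 4-(bromomethyl)phenyl pivalate (2.2 equiv)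
Product: 9, 2,6-bis(4-hydroxybenzyl)-3-iodo-5-methoxyphenol, via bis-pivalate 8, 3-iodo-5-methoxy-2,6-bis[4-(pivaloyloxy)benzyl]phenol (not isolated)
Conditions: NaH (2.2 equiv), toluene, rt → 80 °C; then NaOMe, MeOH, rt; aq NH4Cl
Reagents that add atoms: none (both benzyl groups come from reactant 3)
Why: Heterogeneous C-alkylation of a sodium phenoxide in a non-polar solvent (Claisen/Kornblum-type): the tightly aggregated Na–O ion pair shields oxygen and delivers the benzyl bromide to the two ortho carbons through a Na-bridged cyclic transition state, the second equivalent of NaH re-forms the phenoxide for the second ortho alkylation, and methoxide then cleaves both aryl pivalates while methanol traps any leftover bromide.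

**Step 6**
Reactants: 4, 3-iodophenol; 10, potassium vinyltrifluoroborate
Product: 11, 3-vinylphenol
Conditions: PdCl2(dppf)·CH2Cl2 (2 mol%), Cs2CO3 (3 equiv), THF/H2O (9:1), 80 °C; product filtered through silica and used at once
Reagents that add atoms: none beyond reactant 10 (C=C[B-](F)(F)F.[K+]), which supplies the two bridge carbons
Why: Suzuki–Miyaura vinylation of an aryl iodide, which tolerates the free phenol when extra base is used.

**Step 7 (key step)**
Reactants: 9, 2,6-bis(4-hydroxybenzyl)-3-iodo-5-methoxyphenol; 11, 3-vinylphenol (3 equiv)
Product: 12, bulbocodin D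
Conditions: 10-phenylphenothiazine (5 mol%), Hantzsch ester (1.5 equiv), CySH (10 mol%), degassed DMSO (0.1 M), 390 nm LEDs, rt
Reagents that add atoms: none (only H, delivered from the Hantzsch ester through the thiol)
Why: Photoredox anti-Markovnikov hydroarylation (reductive Giese-type aryl-radical addition): the excited phenothiazine (about −2.1 V) reduces the C–I bond, the ring-A aryl radical adds to the styrene CH2 terminus (about 10^8 M⁻¹ s⁻¹, so 0.3 M alkene outruns cyclisation onto the neighbouring benzyl ring), and the benzylic radical is quenched by thiol H-atom transfer; DMSO hydrogen-bonds the free phenols and suppresses O–H abstraction, and no stereocentre is created.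

## Compound list

1 | p-cresol (4-methylphenol) | Cc1ccc(O)cc1 | starting material
2 | 4-methylphenyl pivalate | Cc1ccc(OC(=O)C(C)(C)C)cc1 | intermediate
3 | 4-(bromomethyl)phenyl pivalate | BrCc1ccc(OC(=O)C(C)(C)C)cc1 | intermediate
4 | 3-iodophenol | Oc1cccc(I)c1 | starting material
5 | 3-iodoanisole | COc1cccc(I)c1 | intermediate
6 | 2-(3-iodo-5-methoxyphenyl)-4,4,5,5-tetramethyl-1,3,2-dioxaborolane | COc1cc(I)cc(B2OC(C)(C)C(C)(C)O2)c1 | intermediate (not isolated)
7 | 3-iodo-5-methoxyphenol | COc1cc(I)cc(O)c1 | intermediate
8 | 3-iodo-5-methoxy-2,6-bis[4-(pivaloyloxy)benzyl]phenol | COc1cc(I)c(Cc2ccc(OC(=O)C(C)(C)C)cc2)c(O)c1Cc1ccc(OC(=O)C(C)(C)C)cc1 | intermediate (not isolated)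
9 | 2,6-bis(4-hydroxybenzyl)-3-iodo-5-methoxyphenol | COc1cc(I)c(Cc2ccc(O)cc2)c(O)c1Cc1ccc(O)cc1 | intermediate
10 | potassium vinyltrifluoroborate | C=C[B-](F)(F)F.[K+] | starting material
11 | 3-vinylphenol | C=Cc1cccc(O)c1 | intermediate
12 | bulbocodin D | COc1cc(CCc2cccc(O)c2)c(Cc2ccc(O)cc2)c(O)c1Cc1ccc(O)cc1 | target

## Summary

**Total step count:** 7. Steps 4 and 5 are each two-stage one-pot operations; counted strictly by transformation the total is 9.

**Longest linear sequence:** 4 steps (3-iodophenol → 5 → 7 → 9 → 12, steps 3, 4, 5, 7; the p-cresol branch, steps 1, 2, 5, 7, is also 4).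

**Steps most likely to fail, with fallbacks:**

1. **Step 5 (double ortho-C-benzylation).** Risks are O-benzylation, some attack at the position para to the phenoxide, and acyl transfer from the pivalate. Fallback: boron-templated ortho-specific route. Oxidise 3 to 4-formylphenyl pivalate (Kornblum oxidation), condense it with 7 and PhB(OH)2 to the 1,3,2-benzodioxaborin, reduce with Et3SiH/TFA to the ortho-benzyl phenol, and repeat for the second ortho position.

2. **Step 7 (radical hydroarylation).** Risks are proto-deiodination of 9, attack of the hindered aryl radical on its ortho-benzyl neighbour, and oligomerisation of 11. Fallback: swap the radical and acceptor roles. Vinylate 9 with 10 (Suzuki–Miyaura) to the ring-A styrene and add the unhindered 3-hydroxyphenyl radical generated from 4 under the same photoredox manifold, so the bridge is closed at the ring-B C(aryl)–CH2 bond instead.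

3. **Step 4 (Ir borylation in the presence of C–I).** Risks are catalyst deactivation or deiodination. Fallback: let boron, not oxygen, mark the future bridge carbon. Mono-methylate resorcinol to 3-methoxyphenol, borylate at C5, then convert the boronate to the iodide by Cu-mediated iododeboronation to reach 7.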